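**Retrosynthetic overview**

- The target is (2S)-pinocembrin carrying at C6 a trans-(1S,6S)-3-methyl-6-isopropylcyclohex-2-enyl group. The aromatic ring A, the pyranone ring and the phenyl ring are taken intact from (2S)-pinocembrin; the cyclohexene is the only ring built and the last ring closed.
- Enabling feature: in the cyclohexene the C(CH3)=CH double bond lies directly next to the aryl-bearing CH, and CH(iPr)–CH2–CH2 completes the ring. This is a Diels–Alder retron in which the carbon bonded to C6 of ring A is a diene terminus and the isopropyl-bearing carbon can carry a formyl group as temporary activating group.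
- Disconnections: isopropyl ⇐ isopropenyl ⇐ acetyl ⇐ trans-formyl (by epimerization) ⇐ endo (4+2) adduct of a 6-[(E)-3-methylbuta-1,3-dienyl]flavanone with acrolein under chiral iminium catalysis.
- Diene ⇐ 6-iodoflavanone + 2-methylbut-1-en-3-yne (hydrozirconation/Negishi); iodide ⇐ 5-OH-directed iodination of 7-O-silyl pinocembrin.
- Ring order: ring A, pyranone and phenyl (pre-formed) → cyclohexene (step 5).

Key step: step 5

Assumption: (2S)-pinocembrin, the natural enantiomer, is taken as the commercial source of the flavanone stereocenter; TBS = tert-butyldimethylsilyl; alcohol 14 is carried as a mixture of carbinol epimers, which step 8 erases.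

**Route**

Step 1
Reactants: 1 (2S)-pinocembrin
Product: 2 (2S)-7-[(tert-butyldimethylsilyl)oxy]-5-hydroxy-2-phenyl-2,3-dihydro-4H-chromen-4-one
Conditions: TBSCl (1.1 equiv), imidazole (2.2 equiv), CH2Cl2, 0 °C
Reagents that add atoms: tert-butyldimethylsilyl chloride, CC(C)(C)[Si](C)(C)Cl
Why: Silyl ether formation should be selective for the more acidic, non-chelated 7-OH, because the 5-OH is held in a hydrogen bond to the C4 carbonyl, and the weakly basic medium should not touch the C2 stereocenter.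

Step 2
Reactants: 2 (2S)-7-[(tert-butyldimethylsilyl)oxy]-5-hydroxy-2-phenyl-2,3-dihydro-4H-chromen-4-one
Product: 3 (2S)-7-[(tert-butyldimethylsilyl)oxy]-5-hydroxy-6-iodo-2-phenyl-2,3-dihydro-4H-chromen-4-one
Conditions: BnNMe3 ICl2 (1.05 equiv), CaCO3, CH2Cl2/MeOH (5:2), rt
Reagents that add atoms: benzyltrimethylammonium dichloroiodate, C[N+](C)(C)Cc1ccccc1.Cl[I-]Cl
Why: Electrophilic aromatic iodination with a dichloroiodate salt should go ortho to the free, chelated 5-OH (C6), the pattern known for 5-hydroxy-7-alkoxy flavonoids, while CaCO3 buffers the HCl so that the silyl ether and C2 survive.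

Step 3
Reactants: 3 (2S)-7-[(tert-butyldimethylsilyl)oxy]-5-hydroxy-6-iodo-2-phenyl-2,3-dihydro-4H-chromen-4-one
Product: 4 (2S)-5,7-bis[(tert-butyldimethylsilyl)oxy]-6-iodo-2-phenyl-2,3-dihydro-4H-chromen-4-one
Conditions: TBSOTf (1.5 equiv), 2,6-lutidine (3 equiv), CH2Cl2, 0 °C to rt
Reagents that add atoms: tert-butyldimethylsilyl trifluoromethanesulfonate, CC(C)(C)[Si](C)(C)OS(=O)(=O)C(F)(F)F
Why: Silyl ether formation with the silyl triflate and a hindered pyridine base should cap the hindered, hydrogen-bonded 5-OH, which would otherwise add to the diene of 8 (chromene formation), without the strong base that opens flavanones.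

Step 4
Reactants: 4 (2S)-5,7-bis[(tert-butyldimethylsilyl)oxy]-6-iodo-2-phenyl-2,3-dihydro-4H-chromen-4-one; 5 2-methylbut-1-en-3-yne
Product: 8 (2S)-5,7-bis[(tert-butyldimethylsilyl)oxy]-6-[(1E)-3-methylbuta-1,3-dien-1-yl]-2-phenyl-2,3-dihydro-4H-chromen-4-one, via dienylzirconocene chloride 6 (not isolated), via dienylzinc chloride 7 (not isolated)
Conditions: 5 (2.0 equiv), Cp2Zr(H)Cl (1.6 equiv), THF, rt; ZnCl2 (1.6 equiv), 0 °C; then 4, Pd2(dba)3 (2.5 mol%), SPhos (10 mol%), THF, 45 °C
Reagents that add atoms: none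
Why: Hydrozirconation of the terminal alkyne (syn addition, Zr at the terminal carbon, alkyne faster than the 1,1-disubstituted alkene), Zr-to-Zn transmetalation and Negishi cross-coupling should give the (E)-diene under base-free conditions that cannot epimerize C2, all Zr–H being consumed before ketone 4 is added.

Step 5
Reactants: 8 (2S)-5,7-bis[(tert-butyldimethylsilyl)oxy]-6-[(1E)-3-methylbuta-1,3-dien-1-yl]-2-phenyl-2,3-dihydro-4H-chromen-4-one; 9 acrolein
Product: 12 (2S)-5,7-bis[(tert-butyldimethylsilyl)oxy]-6-[(1R,6S)-6-formyl-3-methylcyclohex-2-en-1-yl]-2-phenyl-2,3-dihydro-4H-chromen-4-one (cis), via acrolein iminium chloride 10 (not isolated), via cycloadduct iminium chloride 11 (not isolated)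
Conditions: 9 (3 equiv), (5R)-5-benzyl-2,2,3-trimethylimidazolidin-4-one hydrochloride (first-generation MacMillan imidazolidinone, 20 mol%), MeCN/H2O (95:5), −10 °C to rt
Reagents that add atoms: none
Why: The amine salt condenses with acrolein to iminium ion 10, whose low LUMO should let it react with the hindered, electron-rich aryl diene 8 in a concerted, asynchronous (4+2) cycloaddition, and hydrolysis of iminium 11 then releases 12 and the catalyst; the closest known reaction type is the imidazolidinone-catalysed Diels–Alder reaction of acrolein with 1-substituted acyclic dienes, and 8 is a dehydroprenyl-arene diene of the kind used in mulberry-type Diels–Alder chemistry. The cyclohexene is closed by this intermolecular (4+2) cycloaddition, suprafacial on both partners, which forms the C3–C4 and C5–C6 bonds (C1 = methyl-bearing carbon) and leaves the double bond at C1=C2. The regiochemistry follows from the 1-aryl and 3-methyl groups of the diene, which both put the largest HOMO coefficient on the CH2 terminus that bonds to the iminium β-carbon. The formyl-bearing stereocenter is set by the catalyst, whose benzyl group covers one face of the (E)-iminium ion, and the aryl-bearing stereocenter follows from the endo transition state, which places aryl and formyl cis. The flavanone C2 center is too remote to influence the facial choice, so full catalyst control and endo selectivity are needed; the exo (trans) adduct carries the wrong configuration at the aryl-bearing carbon and should be removed here by chromatography, as a cis/trans diastereomer. Chemoselectivity is secured by the substrate, since only acrolein forms an iminium ion (the chromanone carbonyl is hindered and deactivated) and both phenols are capped.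

Step 6
Reactants: 12 (2S)-5,7-bis[(tert-butyldimethylsilyl)oxy]-6-[(1R,6S)-6-formyl-3-methylcyclohex-2-en-1-yl]-2-phenyl-2,3-dihydro-4H-chromen-4-one
Product: 13 (2S)-5,7-bis[(tert-butyldimethylsilyl)oxy]-6-[(1R,6R)-6-formyl-3-methylcyclohex-2-en-1-yl]-2-phenyl-2,3-dihydro-4H-chromen-4-one (trans)
Conditions: pyrrolidine (20 mol%), AcOH (20 mol%), CH2Cl2, rt
Reagents that add atoms: none
Why: Amine-catalysed α-epimerization of the aldehyde through its enamine (thermodynamic control) should invert only the formyl-bearing carbon and place the formyl group trans to the bulky aryl group, the buffered medium being too weakly basic to open the flavanone.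

Step 7
Reactants: 13 (2S)-5,7-bis[(tert-butyldimethylsilyl)oxy]-6-[(1R,6R)-6-formyl-3-methylcyclohex-2-en-1-yl]-2-phenyl-2,3-dihydro-4H-chromen-4-one
Product: 14 (2S)-5,7-bis[(tert-butyldimethylsilyl)oxy]-6-[(1R,6R)-6-(1-hydroxyethyl)-3-methylcyclohex-2-en-1-yl]-2-phenyl-2,3-dihydro-4H-chromen-4-one (carbinol epimers)
Conditions: MeMgBr (1.2 equiv), THF, −78 °C; aq. NH4Cl
Reagents that add atoms: methylmagnesium bromide, C[Mg]Br
Why: Grignard 1,2-addition at low temperature should be chemoselective for the aldehyde over the hindered chromanone carbonyl, which is deactivated by three conjugated oxygen donors, and the new carbinol center is formed without control because step 8 removes it.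

Step 8
Reactants: 14 (2S)-5,7-bis[(tert-butyldimethylsilyl)oxy]-6-[(1R,6R)-6-(1-hydroxyethyl)-3-methylcyclohex-2-en-1-yl]-2-phenyl-2,3-dihydro-4H-chromen-4-one
Product: 15 (2S)-6-[(1R,6R)-6-acetyl-3-methylcyclohex-2-en-1-yl]-5,7-bis[(tert-butyldimethylsilyl)oxy]-2-phenyl-2,3-dihydro-4H-chromen-4-one
Conditions: Dess–Martin periodinane (1.3 equiv), CH2Cl2, 0 °C to rt
Reagents that add atoms: none
Why: Dess–Martin oxidation of the secondary alcohol to the methyl ketone is non-basic and should leave the trans ring stereocenters, the alkene and the silyl ethers intact.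

Step 9
Reactants: 15 (2S)-6-[(1R,6R)-6-acetyl-3-methylcyclohex-2-en-1-yl]-5,7-bis[(tert-butyldimethylsilyl)oxy]-2-phenyl-2,3-dihydro-4H-chromen-4-one
Product: 16 (2S)-5,7-bis[(tert-butyldimethylsilyl)oxy]-6-[(1R,6R)-3-methyl-6-(prop-1-en-2-yl)cyclohex-2-en-1-yl]-2-phenyl-2,3-dihydro-4H-chromen-4-one
Conditions: Cp2Ti(CH2)(Cl)AlMe2 (Tebbe reagent, 1.2 equiv), pyridine (cat.), THF/toluene, −40 to 0 °C
Reagents that add atoms: Tebbe reagent, C[Al](C)C[Ti](Cl)(C1C=CC=C1)C1C=CC=C1
Why: Tebbe methylenation through a titanium methylidene and an oxatitanacyclobutane is non-basic, so neither the α-stereocenter nor the flavanone C3–H should be deprotonated, and it should select the unhindered methyl ketone over the electron-rich, peri-shielded C4 carbonyl.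

Step 10
Reactants: 16 (2S)-5,7-bis[(tert-butyldimethylsilyl)oxy]-6-[(1R,6R)-3-methyl-6-(prop-1-en-2-yl)cyclohex-2-en-1-yl]-2-phenyl-2,3-dihydro-4H-chromen-4-one
Product: 17 (2S)-5,7-bis[(tert-butyldimethylsilyl)oxy]-6-[(1S,6S)-3-methyl-6-(propan-2-yl)cyclohex-2-en-1-yl]-2-phenyl-2,3-dihydro-4H-chromen-4-one
Conditions: H2 (1 atm), RhCl(PPh3)3 (5 mol%), benzene/EtOH (1:1), rt
Reagents that add atoms: none
Why: Homogeneous hydrogenation with RhCl(PPh3)3 discriminates by alkene substitution and should reduce the 1,1-disubstituted isopropenyl group while sparing the trisubstituted ring alkene, as in limonene- and carvone-type substrates, with no new stereocenter formed (the descriptors change only through priority rules).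

Step 11
Reactants: 17 (2S)-5,7-bis[(tert-butyldimethylsilyl)oxy]-6-[(1S,6S)-3-methyl-6-(propan-2-yl)cyclohex-2-en-1-yl]-2-phenyl-2,3-dihydro-4H-chromen-4-one
Product: 18 (2S)-5,7-dihydroxy-6-[(1S,6S)-3-methyl-6-(propan-2-yl)cyclohex-2-en-1-yl]-2-phenyl-2,3-dihydro-4H-chromen-4-one (target)
Conditions: HF·pyridine, pyridine, THF, 0 °C to rt
Reagents that add atoms: none
Why: Fluoride-mediated cleavage of both aryl silyl ethers under buffered conditions should avoid the base that racemizes flavanones and the strong acid that would add a phenol to the ring alkene.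

**Compound list**

1 | (2S)-pinocembrin, (2S)-5,7-dihydroxy-2-phenyl-2,3-dihydro-4H-chromen-4-one | O=C1C[C@@H](c2ccccc2)Oc2cc(O)cc(O)c12 | starting material
2 | (2S)-7-[(tert-butyldimethylsilyl)oxy]-5-hydroxy-2-phenyl-2,3-dihydro-4H-chromen-4-one | O=C1C[C@@H](c2ccccc2)Oc2cc(O[Si](C)(C)C(C)(C)C)cc(O)c12 | intermediate
3 | (2S)-7-[(tert-butyldimethylsilyl)oxy]-5-hydroxy-6-iodo-2-phenyl-2,3-dihydro-4H-chromen-4-one | O=C1C[C@@H](c2ccccc2)Oc2cc(O[Si](C)(C)C(C)(C)C)c(I)c(O)c12 | intermediate
4 | (2S)-5,7-bis[(tert-butyldimethylsilyl)oxy]-6-iodo-2-phenyl-2,3-dihydro-4H-chromen-4-one | O=C1C[C@@H](c2ccccc2)Oc2cc(O[Si](C)(C)C(C)(C)C)c(I)c(O[Si](C)(C)C(C)(C)C)c12 | intermediate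
5 | 2-methylbut-1-en-3-yne | C=C(C)C#C | starting material
6 | chlorido[(1E)-3-methylbuta-1,3-dien-1-yl]bis(cyclopentadienyl)zirconium (formed in the flask) | C=C(C)/C=C/[Zr](Cl)(C1C=CC=C1)C1C=CC=C1 | intermediate
7 | chlorido[(1E)-3-methylbuta-1,3-dien-1-yl]zinc (formed in the flask) | C=C(C)/C=C/[Zn]Cl | intermediate
8 | (2S)-5,7-bis[(tert-butyldimethylsilyl)oxy]-6-[(1E)-3-methylbuta-1,3-dien-1-yl]-2-phenyl-2,3-dihydro-4H-chromen-4-one | O=C1C[C@@H](c2ccccc2)Oc2cc(O[Si](C)(C)C(C)(C)C)c(/C=C/C(C)=C)c(O[Si](C)(C)C(C)(C)C)c12 | intermediate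
9 | acrolein (prop-2-enal) | C=CC=O | starting material
10 | (5R)-5-benzyl-2,2,3-trimethyl-4-oxo-1-[(E)-prop-2-en-1-ylidene]imidazolidin-1-ium chloride (formed in the flask) | C=C/C=[N+]1\[C@H](Cc2ccccc2)C(=O)N(C)C1(C)C.[Cl-] | intermediate
11 | (5R)-5-benzyl-1-{(E)-[(1S,2R)-2-{(2S)-5,7-bis[(tert-butyldimethylsilyl)oxy]-4-oxo-2-phenyl-3,4-dihydro-2H-chromen-6-yl}-4-methylcyclohex-3-en-1-yl]methylidene}-2,2,3-trimethyl-4-oxoimidazolidin-1-ium chloride (formed in the flask) | CC1=C[C@@H](c2c(O[Si](C)(C)C(C)(C)C)cc3c(c2O[Si](C)(C)C(C)(C)C)C(=O)C[C@@H](c2ccccc2)O3)[C@@H](/C=[N+]4\[C@H](Cc5ccccc5)C(=O)N(C)C4(C)C)CC1.[Cl-] | intermediate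
12 | (2S)-5,7-bis[(tert-butyldimethylsilyl)oxy]-6-[(1R,6S)-6-formyl-3-methylcyclohex-2-en-1-yl]-2-phenyl-2,3-dihydro-4H-chromen-4-one (cis) | CC1=C[C@@H](c2c(O[Si](C)(C)C(C)(C)C)cc3c(c2O[Si](C)(C)C(C)(C)C)C(=O)C[C@@H](c2ccccc2)O3)[C@@H](C=O)CC1 | intermediate
13 | (2S)-5,7-bis[(tert-butyldimethylsilyl)oxy]-6-[(1R,6R)-6-formyl-3-methylcyclohex-2-en-1-yl]-2-phenyl-2,3-dihydro-4H-chromen-4-one (trans) | CC1=C[C@@H](c2c(O[Si](C)(C)C(C)(C)C)cc3c(c2O[Si](C)(C)C(C)(C)C)C(=O)C[C@@H](c2ccccc2)O3)[C@H](C=O)CC1 | intermediate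
14 | (2S)-5,7-bis[(tert-butyldimethylsilyl)oxy]-6-[(1R,6R)-6-(1-hydroxyethyl)-3-methylcyclohex-2-en-1-yl]-2-phenyl-2,3-dihydro-4H-chromen-4-one (carbinol epimers) | CC1=C[C@@H](c2c(O[Si](C)(C)C(C)(C)C)cc3c(c2O[Si](C)(C)C(C)(C)C)C(=O)C[C@@H](c2ccccc2)O3)[C@H](C(C)O)CC1 | intermediate
15 | (2S)-6-[(1R,6R)-6-acetyl-3-methylcyclohex-2-en-1-yl]-5,7-bis[(tert-butyldimethylsilyl)oxy]-2-phenyl-2,3-dihydro-4H-chromen-4-one | CC1=C[C@@H](c2c(O[Si](C)(C)C(C)(C)C)cc3c(c2O[Si](C)(C)C(C)(C)C)C(=O)C[C@@H](c2ccccc2)O3)[C@H](C(C)=O)CC1 | intermediate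
16 | (2S)-5,7-bis[(tert-butyldimethylsilyl)oxy]-6-[(1R,6R)-3-methyl-6-(prop-1-en-2-yl)cyclohex-2-en-1-yl]-2-phenyl-2,3-dihydro-4H-chromen-4-one | CC1=C[C@@H](c2c(O[Si](C)(C)C(C)(C)C)cc3c(c2O[Si](C)(C)C(C)(C)C)C(=O)C[C@@H](c2ccccc2)O3)[C@H](C(C)=C)CC1 | intermediate
17 | (2S)-5,7-bis[(tert-butyldimethylsilyl)oxy]-6-[(1S,6S)-3-methyl-6-(propan-2-yl)cyclohex-2-en-1-yl]-2-phenyl-2,3-dihydro-4H-chromen-4-one | CC1=C[C@@H](c2c(O[Si](C)(C)C(C)(C)C)cc3c(c2O[Si](C)(C)C(C)(C)C)C(=O)C[C@@H](c2ccccc2)O3)[C@H](C(C)C)CC1 | intermediate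
18 | (2S)-5,7-dihydroxy-6-[(1S,6S)-3-methyl-6-(propan-2-yl)cyclohex-2-en-1-yl]-2-phenyl-2,3-dihydro-4H-chromen-4-one | CC1=C[C@@H](c2c(O)cc3c(c2O)C(=O)C[C@@H](c2ccccc2)O3)[C@H](C(C)C)CC1 | target

**Step count and risks**

Total step count: 11. Longest linear sequence: 11 steps (1 to 18).

Steps most likely to fail:

Step 5. The cycloaddition may stall because the diene terminus is flanked by two ortho silyloxy groups, the electron-rich diene may decompose under the acidic amine salt, and endo or facial control may erode if bond formation turns stepwise.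

Step 9. The titanium methylidene may also attack the chromanone carbonyl, and the Lewis-acidic aluminium may strip the peri silyl ether. The fallback sets out from 15 and comes back at 16 by a two-stage Peterson olefination in which chemoselectivity is decided in a low-temperature addition. Me3SiCH2MgCl with CeCl3 (THF, −78 °C), a weakly basic organocerium reagent, should add only to the methyl ketone and give (2S)-5,7-bis[(tert-butyldimethylsilyl)oxy]-6-{(1R,6R)-6-[2-hydroxy-1-(trimethylsilyl)propan-2-yl]-3-methylcyclohex-2-en-1-yl}-2-phenyl-2,3-dihydro-4H-chromen-4-one F1 (carbinol epimers). Mild acid (AcOH, NaOAc, THF, 40 °C) should then eliminate the silanol to give 16.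

Step 2. Iodination may go to C8 or twice. The fallback sets out from 2 and comes back at 8, using a metal-phenoxide-directed reaction that can only reach the position ortho to the free 5-OH. Ortho-formylation of the magnesium phenoxide (MgCl2, Et3N, paraformaldehyde, MeCN, 60 °C) should give (2S)-7-[(tert-butyldimethylsilyl)oxy]-5-hydroxy-4-oxo-2-phenyl-3,4-dihydro-2H-chromene-6-carbaldehyde F2. Silylation (TBSOTf, 2,6-lutidine) should give (2S)-5,7-bis[(tert-butyldimethylsilyl)oxy]-4-oxo-2-phenyl-3,4-dihydro-2H-chromene-6-carbaldehyde F3. Barbier addition of 3-bromo-2-methylprop-1-ene with indium (THF/H2O, rt), selective for the aldehyde, should give (2S)-5,7-bis[(tert-butyldimethylsilyl)oxy]-6-(1-hydroxy-3-methylbut-3-en-1-yl)-2-phenyl-2,3-dihydro-4H-chromen-4-one F4 (carbinol epimers). PPTS-catalysed dehydration of this benzylic alcohol toward conjugation (toluene, 50 °C) should give the (E)-diene 8.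

Further compounds
F1 | step 9 | (2S)-5,7-bis[(tert-butyldimethylsilyl)oxy]-6-{(1R,6R)-6-[2-hydroxy-1-(trimethylsilyl)propan-2-yl]-3-methylcyclohex-2-en-1-yl}-2-phenyl-2,3-dihydro-4H-chromen-4-one | CC1=C[C@@H](c2c(O[Si](C)(C)C(C)(C)C)cc3c(c2O[Si](C)(C)C(C)(C)C)C(=O)C[C@@H](c2ccccc2)O3)[C@H](C(C)(O)C[Si](C)(C)C)CC1
F2 | step 2 | (2S)-7-[(tert-butyldimethylsilyl)oxy]-5-hydroxy-4-oxo-2-phenyl-3,4-dihydro-2H-chromene-6-carbaldehyde | O=C1C[C@@H](c2ccccc2)Oc2cc(O[Si](C)(C)C(C)(C)C)c(C=O)c(O)c12
F3 | step 2 | (2S)-5,7-bis[(tert-butyldimethylsilyl)oxy]-4-oxo-2-phenyl-3,4-dihydro-2H-chromene-6-carbaldehyde | O=C1C[C@@H](c2ccccc2)Oc2cc(O[Si](C)(C)C(C)(C)C)c(C=O)c(O[Si](C)(C)C(C)(C)C)c12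
F4 | step 2 | (2S)-5,7-bis[(tert-butyldimethylsilyl)oxy]-6-(1-hydroxy-3-methylbut-3-en-1-yl)-2-phenyl-2,3-dihydro-4H-chromen-4-one | O=C1C[C@@H](c2ccccc2)Oc2cc(O[Si](C)(C)C(C)(C)C)c(C(O)CC(C)=C)c(O[Si](C)(C)C(C)(C)C)c12
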